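**Retrosynthetic overview**

1. Numbering follows the C15 chain: C1≡C2–C3=C4–C5(Cl)–C6(OAc)–C7(O)–C8–C9=C10(Cl)–C11–C12(Br)–C13(O, Et)–C14–C15. The ring oxygen O links C7 and C13; O9 is a temporary oxygen on C9.
2. Late disconnections: C3=C4 (Peterson olefination of a C4 aldehyde), C5–C6 with Cl and O (reagent-controlled γ-chloroallylboration of a C6 aldehyde), C12–Br (inversion of a C12 alcohol), C13–Et (Grignard addition and silane reduction of an eight-membered lactone), C12–O (enolate hydroxylation).
3. Core disconnection: the oxocene, the only ring of the target, is not closed end to end. A 1,3-dioxane (O–C13–O9–C9–C8–C7) is closed at O–C13 and expanded by a Claisen shift (C11–C12 formed, O9–C9 cleaved) to the eight-membered lactone. Ring order: acetonide (protecting ring, removed), then dioxane (temporary), then oxocene.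
4. Enabling feature: in the oxocene ring, C13 stands γ,δ to the ring double bond C9=C10(Cl) (C13–C12–C11–C10=C9), and the ring oxygen sits on C7, 1,3 to C9. A 7,9-diol with a 1-chlorovinyl group on C9 plus a two-carbon orthoester is therefore the full retron of a ring-expanding Claisen rearrangement.
5. Carbon sources: (R)-butanetriol acetonide (C6–C9), 1,1,1-trichloroethane (C10, C11), triethyl orthoacetate (C12, C13), EtMgBr (C14, C15), allyl chloride (C4, C5), 1,3-bis(triisopropylsilyl)propyne (C1–C3).

Key step: step 5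

Remark: the C9 carbinol centre made in step 2 is carried as both epimers (compounds 4, 5, 6, 8, 9), because C9 becomes sp2 in step 5 and both epimers should converge on lactone 10.

**Route**

Step 1
Reactants: 1 (R)-2-(2,2-dimethyl-1,3-dioxolan-4-yl)ethanol
Product: 2 (R)-2-(2,2-dimethyl-1,3-dioxolan-4-yl)acetaldehyde
Conditions: TEMPO (10 mol%), PhI(OAc)2, CH2Cl2, 20 °C
Reagents that add atoms: none
Why: Oxoammonium (TEMPO) oxidation of the primary alcohol should stop at the aldehyde and leave the acetonide and the C7 centre untouched.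

Step 2
Reactants: 2 (R)-2-(2,2-dimethyl-1,3-dioxolan-4-yl)acetaldehyde; 3 1,1,1-trichloroethane
Product: 4 (2RS)-3-chloro-1-[(4R)-2,2-dimethyl-1,3-dioxolan-4-yl]but-3-en-2-ol
Conditions: CrCl2 (excess), THF, 20 °C
Reagents that add atoms: 1,1,1-trichloroethane (3), CC(Cl)(Cl)Cl
Why: CrCl2 reduces the trichloromethyl group to a 1-chlorovinyl chromium species (Nozaki–Hiyama–Takai-type chemistry) that adds chemoselectively to the aldehyde to give the 2-chloroallylic alcohol; the new C9 centre is not controlled and need not be.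

Step 3
Reactants: 4 (2RS)-3-chloro-1-[(4R)-2,2-dimethyl-1,3-dioxolan-4-yl]but-3-en-2-ol
Product: 5 (2R,4RS)-5-chlorohex-5-ene-1,2,4-triol
Conditions: AcOH–H2O 4:1, 40 °C
Reagents that add atoms: none
Why: Acid-catalysed acetonide hydrolysis; the 2-chloroallylic alcohol should resist ionisation because the chlorine destabilises the allyl cation.

Step 4
Reactants: 5 (2R,4RS)-5-chlorohex-5-ene-1,2,4-triol
Product: 6 [(2R,4RS)-5-chloro-2,4-dihydroxyhex-5-en-1-yl] 2,2-dimethylpropanoate
Conditions: t-BuCOCl, pyridine, CH2Cl2, −20 °C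
Reagents that add atoms: pivaloyl chloride, CC(C)(C)C(Cl)=O
Why: Acylation with the bulky acid chloride should be selective for the primary C6 hydroxyl over the two secondary ones, leaving the 7,9-diol free.

Step 5
Reactants: 6 [(2R,4RS)-5-chloro-2,4-dihydroxyhex-5-en-1-yl] 2,2-dimethylpropanoate; 7 triethyl orthoacetate
Product: 10 (5E,8R)-5-chloro-8-[(pivaloyloxy)methyl]-3,4,7,8-tetrahydro-2H-oxocin-2-one (ring-cis C9=C10), via cyclic orthoester 8 (not isolated), via ketene acetal 9 (not isolated)
Conditions: 7 (5 equiv), 2,4,6-trimethylbenzoic acid (10 mol%), o-xylene, 110 °C then 145 °C, EtOH distilled off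
Reagents that add atoms: triethyl orthoacetate (7), CCOC(C)(OCC)OCC
Why: Proposed new method: acid-catalysed exchange of two ethoxy groups of 7 by the diol gives cyclic orthoester 8 (once O9 is bound to C13, the C7 oxygen closes the 1,3-dioxane on the dialkoxycarbenium carbon, forming the O–C13 bond that persists in the target), loss of ethanol through the 1,3-dioxan-2-ylium ion gives ketene acetal 9, and the allyl vinyl ether array C12=C13–O9–C9–C10(Cl)=C11 of 9 undergoes a [3,3]-sigmatropic Claisen shift that forms C11–C12, cleaves the temporary O9–C9 bond and leaves O9 as the lactone carbonyl. The closest known reaction types are the Johnson orthoester Claisen rearrangement of allylic alcohols and the thermal ring expansion of isolated 2-methylene-4-vinyl-1,3-dioxanes to eight-membered lactones; the proposal merges them so that ring closure and rearrangement occur in one flask. The dioxane closes in a 6-exo mode, and the eight-membered ring is never closed end to end but arises by two-atom ring expansion of that dioxane (C12, C11 and C10 enter the ring, O9 leaves it). No stereocentre is created: C7 is untouched and the C9 centre is consumed, so both C9 epimers of 6 should converge (the rearrangement needs the chlorovinyl group pseudo-axial, which the 7,9-anti epimer offers in a chair and the syn epimer in a twist-boat). The step needs ring-cis C9=C10 geometry and the cyclic rather than an open-chain ketene acetal: the tether through the oxygen on C7 holds C8 and C11 on the same side in the bicyclic transition state (a trans-cyclooctene lactone is out of reach), exocyclic C–OEt ionisation of 8 is stereoelectronically preferred, a hindered non-nucleophilic acid and removal of ethanol suppress opening of the dioxanylium ion and ethanolysis of 10, and the chlorine on C10 disfavours ionisation at allylic C9.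

Step 6
Reactants: 10 (5E,8R)-5-chloro-8-[(pivaloyloxy)methyl]-3,4,7,8-tetrahydro-2H-oxocin-2-one
Product: 12 (3R,5E,8R)-5-chloro-3-hydroxy-8-[(pivaloyloxy)methyl]-3,4,7,8-tetrahydro-2H-oxocin-2-one, via potassium enolate 11 (not isolated)
Conditions: KN(SiMe3)2, THF, −78 °C; then 3-phenyl-2-(phenylsulfonyl)oxaziridine, −78 °C; aq. NH4Cl
Reagents that add atoms: 3-phenyl-2-(phenylsulfonyl)oxaziridine, O=S(=O)(N1OC1c1ccccc1)c1ccccc1
Why: Davis oxidation of the lactone enolate: enolate 11 should be hydroxylated from the peripheral face of the folded eight-membered ring, placing the C12 oxygen cis to the C7 substituent (12R).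

Step 7
Reactants: 12 (3R,5E,8R)-5-chloro-3-hydroxy-8-[(pivaloyloxy)methyl]-3,4,7,8-tetrahydro-2H-oxocin-2-one
Product: 13 (3R,5E,8R)-3-(tert-butyldimethylsilyloxy)-5-chloro-8-[(pivaloyloxy)methyl]-3,4,7,8-tetrahydro-2H-oxocin-2-one
Conditions: t-BuMe2SiOTf, 2,6-lutidine, CH2Cl2, −78 to 0 °C
Reagents that add atoms: tert-butyldimethylsilyl triflate, CC(C)(C)[Si](C)(C)OS(=O)(=O)C(F)(F)F
Why: Silylation with the silyl triflate protects the hindered α-hydroxyl before the organometallic step and later steers the hydride in step 9.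

Step 8
Reactants: 13 (3R,5E,8R)-3-(tert-butyldimethylsilyloxy)-5-chloro-8-[(pivaloyloxy)methyl]-3,4,7,8-tetrahydro-2H-oxocin-2-one; 14 ethylmagnesium bromide
Product: 15 hemiketal (7R,12R)-12-(tert-butyldimethylsilyloxy)-10-chloro-13-ethyl-13-hydroxy oxocene with CH2OPiv on C7 (both C13 anomers)
Conditions: EtMgBr, THF, −78 °C; aq. NH4Cl
Reagents that add atoms: ethylmagnesium bromide (14), CC[Mg]Br
Why: Single Grignard addition to the lactone carbonyl at low temperature should give the hemiketal, the hindered pivalate being far less electrophilic than the medium-ring lactone.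

Step 9
Reactants: 15 hemiketal (7R,12R)-12-(tert-butyldimethylsilyloxy)-10-chloro-13-ethyl-13-hydroxy oxocene with CH2OPiv on C7
Product: 16 (7R,12R,13R)-12-(tert-butyldimethylsilyloxy)-10-chloro-13-ethyl oxocene with CH2OPiv on C7 (ring O between C7 and C13)
Conditions: Et3SiH, BF3·OEt2, CH2Cl2, −78 to −40 °C
Reagents that add atoms: none
Why: Reductive deoxygenation of the lactol: BF3 ionises the hemiketal to the cyclic oxocarbenium ion and Et3SiH delivers hydride anti to the neighbouring C12 silyloxy group, which should set C13 as R with H13 cis to H7 (2,8-cis ether).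

Step 10
Reactants: 16 (7R,12R,13R)-12-(tert-butyldimethylsilyloxy)-10-chloro-13-ethyl oxocene with CH2OPiv on C7
Product: 17 (7R,12R,13R)-10-chloro-13-ethyl-12-hydroxy oxocene with CH2OPiv on C7
Conditions: Bu4NF, THF, 0 to 20 °C
Reagents that add atoms: none
Why: Fluoride cleaves the silyl ether while the pivalate, the vinyl chloride and the ring ether are inert.

Step 11
Reactants: 17 (7R,12R,13R)-10-chloro-13-ethyl-12-hydroxy oxocene with CH2OPiv on C7
Product: 18 (7R,12S,13R)-12-bromo-10-chloro-13-ethyl oxocene with CH2OPiv on C7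
Conditions: CBr4, P(n-C8H17)3, toluene, 70 °C
Reagents that add atoms: carbon tetrabromide, BrC(Br)(Br)Br
Why: Appel-type bromination: the alkoxyphosphonium ion is displaced by bromide with inversion (SN2), turning the 12R alcohol into the 12S bromide trans to the ethyl group.

Step 12
Reactants: 18 (7R,12S,13R)-12-bromo-10-chloro-13-ethyl oxocene with CH2OPiv on C7
Product: 19 (7R,12S,13R)-12-bromo-10-chloro-13-ethyl oxocene with CH2OH on C7
Conditions: i-Bu2AlH, CH2Cl2, −78 °C; aq. KNaC4H4O6
Reagents that add atoms: none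
Why: Reductive removal of the pivalate at low temperature should spare the secondary bromide and the vinyl chloride.

Step 13
Reactants: 19 (7R,12S,13R)-12-bromo-10-chloro-13-ethyl oxocene with CH2OH on C7
Product: 20 (7R,12S,13R)-12-bromo-10-chloro-13-ethyl oxocene-7-carbaldehyde (C6 aldehyde)
Conditions: Dess–Martin periodinane, NaHCO3, CH2Cl2, 0 to 20 °C
Reagents that add atoms: none
Why: Dess–Martin oxidation gives the α-alkoxy aldehyde under buffered conditions that should not epimerise C7.

Step 14
Reactants: 20 (7R,12S,13R)-12-bromo-10-chloro-13-ethyl oxocene-7-carbaldehyde; 21 allyl chloride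
Product: 22 (5S,6S,7R,12S,13R)-12-bromo-5,10-dichloro-7,13-epoxypentadeca-3,9-dien-6-ol lacking C1 and C2, that is the C6 alcohol with a C5 chloride and a C3=C4 vinyl group
Conditions: 21, LiN(c-C6H11)2, (+)-Ipc2BOMe, THF–Et2O, −95 °C; BF3·OEt2; then 20, −95 °C; HOCH2CH2NH2 work-up
Reagents that add atoms: allyl chloride (21), C=CCCl
Why: Asymmetric γ-chloroallylboration: the (Z)-γ-chloroallylborane made in the flask reacts through a chair (Zimmerman–Traxler) transition state to give the syn chlorohydrin, and the isopinocampheyl groups derived from (−)-α-pinene should direct attack to the Re face of the aldehyde, setting 5S and 6S against the intrinsic Felkin preference.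

Step 15
Reactants: 22 C6 alcohol with C5 chloride and terminal vinyl group
Product: 23 (5S,6S,7R,12S,13R) C6 acetate with C5 chloride and terminal vinyl group
Conditions: Ac2O, pyridine, DMAP (cat.), CH2Cl2, 0 °C
Reagents that add atoms: acetic anhydride, CC(=O)OC(C)=O
Why: Standard acetylation installs the C6 acetate of the target and blocks epoxide closure of the chlorohydrin.

Step 16
Reactants: 23 C6 acetate with C5 chloride and terminal vinyl group
Product: 25 (5R,6S,7R,12S,13R) α-chloro aldehyde (C4 aldehyde; 5R only by a change of CIP priority), via vicinal diol 24 (not isolated)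
Conditions: OsO4 (2 mol%), NaIO4, 2,6-lutidine, dioxane–H2O 3:1, 20 °C
Reagents that add atoms: sodium periodate, [Na+].[O-]I(=O)(=O)=O (terminal oxygen source, relayed by the catalytic OsO4)
Why: Lemieux–Johnson cleavage: OsO4 should dihydroxylate the monosubstituted alkene much faster than the electron-poor trisubstituted ring vinyl chloride, and periodate cleaves diol 24 to the aldehyde.

Step 17
Reactants: 25 α-chloro aldehyde; 26 1,3-bis(triisopropylsilyl)propyne
Product: 27 (3Z,5S,6S,7R,9E,12S,13R)-6-acetoxy-12-bromo-5,10-dichloro-7,13-epoxy-1-(triisopropylsilyl)pentadeca-3,9-dien-1-yne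
Conditions: 26, n-BuLi, THF, −78 °C; then 25, −78 to −20 °C; aq. NH4Cl
Reagents that add atoms: 1,3-bis(triisopropylsilyl)propyne (26), CC(C)[Si](C(C)C)(C(C)C)CC#C[Si](C(C)C)(C(C)C)C(C)C
Why: Peterson olefination with the lithiated bis-silyl propyne: addition to the aldehyde and syn-elimination of the bulky silanolate should give the (Z)-enyne selectively.

Step 18
Reactants: 27 silylated (Z)-enyne
Product: 28 (3Z,5S,6S,7R,9E,12S,13R)-6-acetoxy-12-bromo-5,10-dichloro-7,13-epoxypentadeca-3,9-dien-1-yne (target)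
Conditions: Bu4NF, AcOH, THF, −20 to 0 °C
Reagents that add atoms: none
Why: Buffered fluoride removes the alkynyl silyl group and should leave the acetate, the allylic chloride and the bromide untouched.

**Compound list**

1 | (R)-2-(2,2-dimethyl-1,3-dioxolan-4-yl)ethanol | CC1(C)OC[C@@H](CCO)O1 | starting material
2 | (R)-2-(2,2-dimethyl-1,3-dioxolan-4-yl)acetaldehyde | CC1(C)OC[C@@H](CC=O)O1 | intermediate
3 | 1,1,1-trichloroethane | CC(Cl)(Cl)Cl | starting material
4 | (2RS)-3-chloro-1-[(4R)-2,2-dimethyl-1,3-dioxolan-4-yl]but-3-en-2-ol (both C9 epimers) | CC1(C)OC[C@@H](CC(O)C(Cl)=C)O1 | intermediate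
5 | (2R,4RS)-5-chlorohex-5-ene-1,2,4-triol | OC[C@H](O)CC(O)C(Cl)=C | intermediate
6 | [(2R,4RS)-5-chloro-2,4-dihydroxyhex-5-en-1-yl] 2,2-dimethylpropanoate | CC(C)(C)C(=O)OC[C@H](O)CC(O)C(Cl)=C | intermediate
7 | triethyl orthoacetate | CCOC(C)(OCC)OCC | starting material
8 | [(4R)-6-(1-chloroethenyl)-2-ethoxy-2-methyl-1,3-dioxan-4-yl]methyl 2,2-dimethylpropanoate (epimers at dioxane C2 and C6) | CCOC1(C)O[C@@H](COC(=O)C(C)(C)C)CC(C(Cl)=C)O1 | intermediate
9 | [(4R)-6-(1-chloroethenyl)-2-methylidene-1,3-dioxan-4-yl]methyl 2,2-dimethylpropanoate (epimers at dioxane C6) | C=C1O[C@@H](COC(=O)C(C)(C)C)CC(C(Cl)=C)O1 | intermediate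
10 | (5E,8R)-5-chloro-8-[(pivaloyloxy)methyl]-3,4,7,8-tetrahydro-2H-oxocin-2-one | CC(C)(C)C(=O)OC[C@H]1C/C=C(/Cl)CCC(=O)O1 | intermediate
11 | potassium enolate of 10 (C12=C13–OK) | CC(C)(C)C(=O)OC[C@H]1C/C=C(/Cl)C/C=C(/[O-])O1.[K+] | intermediate
12 | (3R,5E,8R)-5-chloro-3-hydroxy-8-[(pivaloyloxy)methyl]-3,4,7,8-tetrahydro-2H-oxocin-2-one | CC(C)(C)C(=O)OC[C@H]1C/C=C(/Cl)C[C@@H](O)C(=O)O1 | intermediate
13 | (3R,5E,8R)-3-(tert-butyldimethylsilyloxy)-5-chloro-8-[(pivaloyloxy)methyl]-3,4,7,8-tetrahydro-2H-oxocin-2-one | CC(C)(C)C(=O)OC[C@H]1C/C=C(/Cl)C[C@@H](O[Si](C)(C)C(C)(C)C)C(=O)O1 | intermediate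
14 | ethylmagnesium bromide | CC[Mg]Br | starting material
15 | hemiketal: (7R,12R)-12-(tert-butyldimethylsilyloxy)-10-chloro-13-ethyl-13-hydroxy oxocene, CH2OPiv on C7 (C13 anomers) | CC(C)(C)C(=O)OC[C@H]1C/C=C(/Cl)C[C@@H](O[Si](C)(C)C(C)(C)C)C(O)(CC)O1 | intermediate
16 | (7R,12R,13R)-12-(tert-butyldimethylsilyloxy)-10-chloro-13-ethyl oxocene, CH2OPiv on C7 | CC(C)(C)C(=O)OC[C@H]1C/C=C(/Cl)C[C@@H](O[Si](C)(C)C(C)(C)C)[C@@H](CC)O1 | intermediate
17 | (7R,12R,13R)-10-chloro-13-ethyl-12-hydroxy oxocene, CH2OPiv on C7 | CC(C)(C)C(=O)OC[C@H]1C/C=C(/Cl)C[C@@H](O)[C@@H](CC)O1 | intermediate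
18 | (7R,12S,13R)-12-bromo-10-chloro-13-ethyl oxocene, CH2OPiv on C7 | CC(C)(C)C(=O)OC[C@H]1C/C=C(/Cl)C[C@H](Br)[C@@H](CC)O1 | intermediate
19 | (7R,12S,13R)-12-bromo-10-chloro-13-ethyl oxocene, CH2OH on C7 | OC[C@H]1C/C=C(/Cl)C[C@H](Br)[C@@H](CC)O1 | intermediate
20 | (7R,12S,13R)-12-bromo-10-chloro-13-ethyl oxocene-7-carbaldehyde | O=C[C@H]1C/C=C(/Cl)C[C@H](Br)[C@@H](CC)O1 | intermediate
21 | allyl chloride | C=CCCl | starting material
22 | (5S,6S,7R,12S,13R) chlorohydrin: C6–OH, C5–Cl, C3=C4 vinyl on the bromo-chloro oxocene | C=C[C@H](Cl)[C@@H](O)[C@H]1C/C=C(/Cl)C[C@H](Br)[C@@H](CC)O1 | intermediate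
23 | (5S,6S,7R,12S,13R) acetate of 22 | C=C[C@H](Cl)[C@@H](OC(C)=O)[C@H]1C/C=C(/Cl)C[C@H](Br)[C@@H](CC)O1 | intermediate
24 | vicinal diol from 23 (C3–OH, C4–OH; C4 epimers; C5, C6, C7, C12, C13 as in 23) | OCC(O)[C@H](Cl)[C@@H](OC(C)=O)[C@H]1C/C=C(/Cl)C[C@H](Br)[C@@H](CC)O1 | intermediate
25 | (5R,6S,7R,12S,13R) α-chloro aldehyde (C4 aldehyde, spatial arrangement as in 23) | O=C[C@H](Cl)[C@@H](OC(C)=O)[C@H]1C/C=C(/Cl)C[C@H](Br)[C@@H](CC)O1 | intermediate
26 | 1,3-bis(triisopropylsilyl)propyne | CC(C)[Si](C(C)C)(C(C)C)CC#C[Si](C(C)C)(C(C)C)C(C)C | starting material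
27 | (3Z,5S,6S,7R,9E,12S,13R)-6-acetoxy-12-bromo-5,10-dichloro-7,13-epoxy-1-(triisopropylsilyl)pentadeca-3,9-dien-1-yne | CC(C)[Si](C(C)C)(C(C)C)C#C/C=C\[C@H](Cl)[C@@H](OC(C)=O)[C@H]1C/C=C(/Cl)C[C@H](Br)[C@@H](CC)O1 | intermediate
28 | (3Z,5S,6S,7R,9E,12S,13R)-6-acetoxy-12-bromo-5,10-dichloro-7,13-epoxypentadeca-3,9-dien-1-yne | C#C/C=C\[C@H](Cl)[C@@H](OC(C)=O)[C@H]1C/C=C(/Cl)C[C@H](Br)[C@@H](CC)O1 | target

**Step count and risks**

Total step count: 18. Longest linear sequence: 18 steps (1 to 28).

Steps most likely to fail: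

Step 5 (Proposed new method). What may go wrong: endocyclic ionisation of orthoester 8 to an open-chain ketene acetal that rearranges with the wrong alkene geometry, or acid-induced opening of the dioxanylium ion and ethanolysis of the strained lactone. The fallback uses the known stepwise generation of the same ketene acetal and sets out from 6. Transacetalisation of 6 with 2-(phenylselanyl)acetaldehyde diethyl acetal (PPTS, toluene, 110 °C) gives the selenoacetal [(4R)-6-(1-chloroethenyl)-2-(phenylselanylmethyl)-1,3-dioxan-4-yl]methyl pivalate F1. Oxidation with NaIO4/NaHCO3 in MeOH–H2O gives the selenoxide F2. Heating F2 with DBU in xylene at 140 °C causes syn-elimination to ketene acetal 9, which rearranges thermally, and the route is rejoined at 10.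

Step 9 (with step 8). What may go wrong: ring-opening of the hemiketal to the hydroxy ketone and direct reduction of that ketone instead of the cyclic oxocarbenium ion, or double Grignard addition in step 8, in either case with loss of the medium ring. The fallback sets out from 13 and uses the thionolactone route. Lawesson's reagent (toluene, 110 °C) converts 13 into the thionolactone F3. EtLi (THF, −78 °C) followed by MeI gives the S-methyl mixed thioketal F4. Radical desulfurisation with Ph3SnH and AIBN (toluene, 110 °C) should deliver hydrogen to the C13 radical from the less hindered face, and the route is rejoined at 16.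

Step 17. What may go wrong: enolisation of the α-chloro aldehyde by the basic lithium reagent, with β-elimination of acetate or epimerisation at C5, or epoxide closure of the intermediate alkoxide onto the C5 chloride. The fallback sets out from 25 and uses a less basic ylide followed by cross-coupling. Stork–Zhao olefination (Ph3P+CH2I I−, NaN(SiMe3)2, THF, −78 °C) gives the (Z)-vinyl iodide F5. Sonogashira coupling with trimethylsilylacetylene (Pd(PPh3)4, CuI, Et2NH, 20 °C) gives the trimethylsilyl (Z)-enyne F6. Bu4NF/AcOH then removes the silyl group, and the route is rejoined at 28.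

**Further compounds**

F1 | step 5 | [(4R)-6-(1-chloroethenyl)-2-(phenylselanylmethyl)-1,3-dioxan-4-yl]methyl 2,2-dimethylpropanoate | c1ccccc1[Se]CC1O[C@@H](COC(=O)C(C)(C)C)CC(C(Cl)=C)O1
F2 | step 5 | selenoxide of F1 | O=[Se](c1ccccc1)CC1O[C@@H](COC(=O)C(C)(C)C)CC(C(Cl)=C)O1
F3 | step 9 | (3R,5E,8R)-3-(tert-butyldimethylsilyloxy)-5-chloro-8-[(pivaloyloxy)methyl]-3,4,7,8-tetrahydro-2H-oxocine-2-thione | CC(C)(C)C(=O)OC[C@H]1C/C=C(/Cl)C[C@@H](O[Si](C)(C)C(C)(C)C)C(=S)O1
F4 | step 9 | (7R,12R)-12-(tert-butyldimethylsilyloxy)-10-chloro-13-ethyl-13-(methylsulfanyl) oxocene, CH2OPiv on C7 (C13 epimers) | CC(C)(C)C(=O)OC[C@H]1C/C=C(/Cl)C[C@@H](O[Si](C)(C)C(C)(C)C)C(CC)(SC)O1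
F5 | step 17 | (3Z,5S,6S,7R,12S,13R) vinyl iodide: C3 iodide, C3=C4, C5–Cl, C6–OAc on the bromo-chloro oxocene | I/C=C\[C@H](Cl)[C@@H](OC(C)=O)[C@H]1C/C=C(/Cl)C[C@H](Br)[C@@H](CC)O1
F6 | step 17 | (3Z,5S,6S,7R,9E,12S,13R)-6-acetoxy-12-bromo-5,10-dichloro-7,13-epoxy-1-(trimethylsilyl)pentadeca-3,9-dien-1-yne | C[Si](C)(C)C#C/C=C\[C@H](Cl)[C@@H](OC(C)=O)[C@H]1C/C=C(/Cl)C[C@H](Br)[C@@H](CC)O1
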